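**Retrosynthetic overview**
- Feature used: on the cyclohexane ring the CH2OAr on quaternary C1 and the CH3 on C2 are cis, so both carbons come from one cis-fused five-membered lactone acetal (acetal carbon → CH2O on C1, carbonyl carbon → CH3 on C2).
- Late stage: the 3-hydroxypropyl chain from a C6 allyl group (hydroboration, last step), the aryl ether by Mitsunobu reaction of the C1 neopentyl alcohol with isofraxidin, the C5 isopropylidene from the C5 ketone through a β-lactone.
- Middle: the lactone acetal is reduced and re-closed as a cis-fused oxolane before any enolate chemistry; the allyl group enters at C6 by α′-alkylation of the bicyclic enone on its convex face; the oxolane is later opened at the CH2 on C2 (→ C2–CH3 and C1–CH2OH).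
- Key disconnection: [4+2] of (5S)-5-menthyloxy-4-methylbutenolide with 1-methoxy-3-(trimethylsilyloxy)butadiene, forming C1–C6 and C2–C3 and setting C1 and C2.
- Ring order: butenolide (bought) → carbocycle (step 2) → oxolane in place of the lactone (step 4) → oxolane opened (step 11); the coumarin is brought in intact.

Key step: step 2

Convention: ring carbons of all intermediates carry the target locants (C1 quaternary with CH3 and CH2O; C2; C3; C4; C5 carbonyl/isopropylidene; C6 side chain); α is the face of the C1 CH2O group, β the face of the C1 methyl.
Remark: it is assumed that the (5S) acetal epimer 3 is the one that crystallises; if it does not, the epimers are separated by chromatography and the unwanted one is re-equilibrated with acid.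

**Step 1**
Reactants: 1 5-hydroxy-4-methylfuran-2(5H)-one; 2 (+)-menthol
Product: 3 (5S)-5-menthyloxy-4-methylfuran-2(5H)-one
Conditions: p-TsOH (cat.), toluene, reflux with azeotropic removal of water; crystallisation from hexane
Reagents that add atoms: none
Why: Acid-catalysed acetalisation of the cyclic hemiacetal gives both C5 epimers, which interconvert under the acid, so crystallisation should deliver the (5S) epimer, whose acetal centre is the only source of asymmetric induction later.

**Step 2**
Reactants: 3 (5S)-5-menthyloxy-4-methylfuran-2(5H)-one; 4 (E)-1-methoxy-3-(trimethylsilyloxy)buta-1,3-diene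
Product: 6 cis-fused enone lactone acetal, via silyl enol ether cycloadduct 5 (not isolated)
Conditions: 4 (3 equiv), toluene, 130 °C, sealed tube; then 0.1 M HCl, THF, 0 °C
Reagents that add atoms: none
Why: Thermal normal-demand [4+2] cycloaddition, concerted but strongly asynchronous: the nucleophilic CH2 terminus of the diene bonds to the lactone β-carbon (C1–C6, quaternary C1) ahead of the bond from the methoxy-bearing terminus to the α-carbon (C2–C3); the closest known reaction type is the Diels–Alder addition of 1-alkoxy-3-silyloxybutadienes to 5-alkoxy-2(5H)-furanones. The carbocycle is closed by suprafacial addition of both diene termini to one face of the endocyclic C=C, so the six-membered ring is necessarily cis-fused to the lactone. C1 and C2 are both set by the acetal carbon of 3: the diene approaches the face anti to the menthyloxy group, which puts the C1 methyl and C2–H on the menthyloxy side. The regiochemistry that is needed (carbonyl at C5, CH2 at C6) is secured by the matched polarisation of the partners, the largest HOMO coefficient of the diene (CH2 terminus) meeting the largest LUMO coefficient of the butenolide (β-carbon). The methoxy-bearing carbon of 5 forms as an endo/exo mixture that is erased when dilute acid hydrolyses the silyl enol ether and eliminates methanol to the enone. The β-methyl group retards the addition, hence excess diene and 130 °C; the face selectivity depends only on the rigid acetal centre and should hold at that temperature.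

**Step 3**
Reactants: 6 cis-fused enone lactone acetal
Product: 7 cis-4,5-bis(hydroxymethyl)-5-methylcyclohex-2-en-1-ol
Conditions: 6 added to LiAlH4, THF, −40 → 0 °C; H2O, aq. NaOH work-up
Reagents that add atoms: none
Why: Hydride reduction should take the enone carbonyl by 1,2-addition and the lactone acetal to the cis-1,4-diol with loss of menthol; this removes the auxiliary and also the lactone carbonyl, which makes C2–H (α to the lactone, γ to the enone) more acidic than the α′-hydrogens at C6 and would misdirect the later enolate alkylation; the C5 carbinol forms as an inconsequential mixture.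

**Step 4**
Reactants: 7 cis-4,5-bis(hydroxymethyl)-5-methylcyclohex-2-en-1-ol
Product: 9 cis-fused oxolane allylic alcohol, via monotosylate 8 (not isolated)
Conditions: TsCl (1.1 equiv), pyridine, 0 → 50 °C
Reagents that add atoms: none
Why: Selective sulfonylation of the less hindered primary hydroxyl (CH2OH on C2) followed by intramolecular Williamson-type 5-exo-tet displacement by the neopentyl hydroxyl should close the cis-fused oxolane, which masks both primary oxygens, gives a rigid bicycle for face control at C6 and leaves the two CH2O carbons distinguishable by their steric environment.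

**Step 5**
Reactants: 9 cis-fused oxolane allylic alcohol
Product: 10 cis-fused oxolane enone
Conditions: activated MnO2 (excess), CH2Cl2, rt
Reagents that add atoms: none
Why: MnO2 oxidises allylic alcohols chemoselectively, so both C5 epimers should converge on the enone, in which C2–H is now only an ordinary γ-hydrogen.

**Step 6**
Reactants: 10 cis-fused oxolane enone
Product: 12 6β-allyl oxolane enone, via lithium dienolate 11 (not isolated)
Conditions: LiN(i-Pr)2 (1.1 equiv), THF, −78 °C; allyl bromide, DMPU, −78 → −30 °C
Reagents that add atoms: allyl bromide, C=CCBr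
Why: Kinetic α′-deprotonation of the enone (only C6 carries α′-hydrogens) gives the cross-conjugated lithium dienolate, which is alkylated at C6 by SN2 on allyl bromide; the electrophile should approach the convex β-face of the cis-fused bicycle, anti to the pseudo-axial C1–CH2O arm and away from the C2–CH2O arm, so the new C6 stereocenter carries the allyl group cis to the C1 methyl.

**Step 7**
Reactants: 12 6β-allyl oxolane enone
Product: 14 6β-allyl oxolane ketone, via lithium enolate 13 (not isolated)
Conditions: Li (2.2 equiv), NH3 (l)/THF, t-BuOH (1 equiv), −78 °C; then NH4Cl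
Reagents that add atoms: none
Why: Dissolving-metal conjugate reduction (two electron transfers, β-protonation) gives the C4=C5 lithium enolate, which is protonated on quench; the isolated terminal alkene and the ether are inert, and C6 is not part of the enolate and keeps its configuration.

**Step 8**
Reactants: 15 2-methylpropanoyl chloride; 16 benzenethiol
Product: 17 S-phenyl 2-methylpropanethioate
Conditions: pyridine, CH2Cl2, 0 °C → rt
Reagents that add atoms: none
Why: Acyl substitution of the acid chloride by the thiol gives the thioester needed for the β-lactone olefination.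

**Step 9**
Reactants: 14 6β-allyl oxolane ketone; 17 S-phenyl 2-methylpropanethioate
Product: 19 spiro β-lactone, via lithium aldolate 18 (not isolated)
Conditions: 17, LiN(i-Pr)2, THF, −78 °C; then 14, −78 → 0 °C; aq. NH4Cl
Reagents that add atoms: none
Why: Aldol addition of the thioester lithium enolate to the ketone and 4-exo-trig closure of the aldolate with loss of thiophenoxide (β-lactone synthesis from thioester enolates) should give the spiro β-lactone; the enolate is a weak base, so the epimerisable C6 centre is left alone, and the C5 configuration is irrelevant.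

**Step 10**
Reactants: 19 spiro β-lactone
Product: 20 isopropylidene oxolane
Conditions: SiO2, cyclohexane, 80 °C
Reagents that add atoms: none
Why: Thermal [2+2] cycloreversion of the β-lactone loses CO2 and places the double bond only between C5 and the former enolate carbon, giving the tetrasubstituted alkene without base and well below the temperature at which the 1,5-diene could undergo a Cope rearrangement.

**Step 11**
Reactants: 20 isopropylidene oxolane
Product: 22 bromo alcohol, via bromo borinate 21 (not isolated)
Conditions: Me2BBr (2 equiv), Et3N (0.2 equiv), CH2Cl2, 0 °C → rt; aq. NaHCO3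
Reagents that add atoms: bromodimethylborane, CB(C)Br
Why: Lewis-acid ether cleavage: boron binds the oxolane oxygen and bromide opens the oxonium by SN2 at the less hindered CH2 (on C2) because the other α-carbon is neopentyl, so hydrolysis of the borinate should give the C2 bromomethyl compound with the C1 hydroxymethyl free; triethylamine scavenges HBr to protect the alkenes.

**Step 12**
Reactants: 22 bromo alcohol
Product: 23 C1 neopentyl alcohol with the C2 methyl
Conditions: Bu3SnH, Et3B (cat.), air, toluene, rt
Reagents that add atoms: none
Why: Radical-chain dehalogenation under neutral conditions should reduce the primary bromide to the C2 methyl group without forming an alkoxide, so reclosure to the oxolane is avoided, and hydrogen transfer from tin should outrun cyclisation onto the remote alkenes.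

**Step 13**
Reactants: 23 C1 neopentyl alcohol with the C2 methyl; 24 isofraxidin
Product: 25 allyl aryl ether
Conditions: PPh3, DIAD, THF (concentrated), sonication, rt
Reagents that add atoms: none
Why: Mitsunobu reaction: the acidic 7-hydroxycoumarin protonates the betaine and its phenoxide displaces the alkoxyphosphonium group at the primary CH2 (SN2, no stereocenter involved); the displacement is slow at a neopentyl carbon, hence high concentration and sonication, and elimination cannot compete because C1 bears no hydrogen.

**Step 14**
Reactants: 25 allyl aryl ether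
Product: 27 target CNP0311605.1, via alkylborane 26 (not isolated)
Conditions: 9-BBN (1.3 equiv), THF, 0 °C → rt; then 30% H2O2, aq. NaOAc, 0 °C → rt
Reagents that add atoms: hydrogen peroxide, OO
Why: Anti-Markovnikov hydroboration of the terminal alkene with the bulky 9-BBN should be selective over the tetrasubstituted isopropylidene alkene and the conjugated coumarin lactone, and buffered peroxide oxidation (retention at carbon) gives the primary alcohol without opening the coumarin.

**Compound list**
1 | 5-hydroxy-4-methylfuran-2(5H)-one | CC1=CC(=O)OC1O | starting material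
2 | (+)-menthol, (1S,2R,5S)-5-methyl-2-(propan-2-yl)cyclohexan-1-ol | C[C@H]1CC[C@@H]([C@H](C1)O)C(C)C | starting material
3 | (5S)-4-methyl-5-{[(1S,2R,5S)-5-methyl-2-(propan-2-yl)cyclohexyl]oxy}furan-2(5H)-one | C[C@H]1CC[C@@H]([C@H](C1)O[C@H]2OC(=O)C=C2C)C(C)C | intermediate
4 | (E)-1-methoxy-3-(trimethylsilyloxy)buta-1,3-diene | CO/C=C/C(=C)O[Si](C)(C)C | starting material
5 | primary cycloadduct: cis-fused (3S)-3-menthyloxy-7-methoxy-3a-methyl-5-(trimethylsilyloxy)-3a,4,7,7a-tetrahydro-2-benzofuran-1(3H)-one, methoxy carbon as a mixture | C[C@H]1CC[C@@H]([C@H](C1)O[C@H]2OC(=O)[C@@H]3C(OC)C=C(O[Si](C)(C)C)C[C@]23C)C(C)C | intermediate (not isolated)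
6 | (3S,3aS,7aR)-3-[(1S,2R,5S)-menthyloxy]-3a-methyl-3a,4-dihydro-2-benzofuran-1,5(3H,7aH)-dione; angular methyl, ring-fusion H and menthyloxy on one face | C[C@H]1CC[C@@H]([C@H](C1)O[C@H]2OC(=O)[C@@H]3C=CC(=O)C[C@]23C)C(C)C | intermediate
7 | cis-4,5-bis(hydroxymethyl)-5-methylcyclohex-2-en-1-ol (both CH2OH α, C1 methyl β; carbinol epimers) | OC[C@]1(C)[C@H](CO)C=CC(O)C1 | intermediate
8 | monotosylate of 7 at the CH2OH on C2 | OC[C@]1(C)[C@H](COS(=O)(=O)c2ccc(C)cc2)C=CC(O)C1 | intermediate (not isolated)
9 | (3aS,7aR)-3a-methyl-1,3,3a,4,5,7a-hexahydro-2-benzofuran-5-ol (carbinol epimers) | O1C[C@]2(C)[C@H](C1)C=CC(O)C2 | intermediate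
10 | (3aS,7aR)-3a-methyl-1,3,3a,7a-tetrahydro-2-benzofuran-5(4H)-one | O1C[C@]2(C)[C@H](C1)C=CC(=O)C2 | intermediate
11 | lithium dienolate of 10 (C3=C4–C5(OLi)=C6) | O1C[C@]2(C)[C@H](C1)C=CC(O[Li])=C2 | intermediate (not isolated)
12 | (3aR,4S,7aR)-3a-methyl-4-(prop-2-en-1-yl)-1,3,3a,7a-tetrahydro-2-benzofuran-5(4H)-one (allyl cis to the angular methyl) | O1C[C@]2(C)[C@H](C1)C=CC(=O)[C@H]2CC=C | intermediate
13 | lithium enolate (C4=C5–OLi) formed in the reduction of 12 | O1C[C@]2(C)[C@H](C1)CC=C(O[Li])[C@H]2CC=C | intermediate (not isolated)
14 | (3aR,4S,7aR)-3a-methyl-4-(prop-2-en-1-yl)hexahydro-2-benzofuran-5(3H)-one | O1C[C@]2(C)[C@H](C1)CCC(=O)[C@H]2CC=C | intermediate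
15 | 2-methylpropanoyl chloride | CC(C)C(Cl)=O | starting material
16 | benzenethiol | Sc1ccccc1 | starting material
17 | S-phenyl 2-methylpropanethioate | CC(C)C(=O)Sc1ccccc1 | intermediate
18 | lithium aldolate of 14 with the enolate of 17 (C5 epimers) | O1C[C@]2(C)[C@H](C1)CCC(O[Li])(C(C)(C)C(=O)Sc3ccccc3)[C@H]2CC=C | intermediate (not isolated)
19 | spiro β-lactone: 3,3-dimethyloxetan-2-one spiro-fused at C5 of the 6β-allyl oxolane bicycle (C5 epimers) | O1C[C@]2(C)[C@H](C1)CCC3(OC(=O)C3(C)C)[C@H]2CC=C | intermediate
20 | (3aS,4R,7aR)-3a-methyl-5-(propan-2-ylidene)-4-(prop-2-en-1-yl)octahydro-2-benzofuran | O1C[C@]2(C)[C@H](C1)CCC(=C(C)C)[C@H]2CC=C | intermediate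
21 | dimethylborinate of 22 (C1–CH2–O–BMe2, C2–CH2Br) | CB(C)OC[C@]1(C)[C@H](CBr)CCC(=C(C)C)[C@H]1CC=C | intermediate (not isolated)
22 | bromo alcohol: C1 α-CH2OH and β-CH3, C2 α-CH2Br, C5 isopropylidene, C6 β-allyl | OC[C@]1(C)[C@H](CBr)CCC(=C(C)C)[C@H]1CC=C | intermediate
23 | [(1R,2R,6R)-1,6-dimethyl-3-(propan-2-ylidene)-2-(prop-2-en-1-yl)cyclohexyl]methanol | OC[C@]1(C)[C@H](C)CCC(=C(C)C)[C@H]1CC=C | intermediate
24 | isofraxidin, 7-hydroxy-6,8-dimethoxy-2H-chromen-2-one | COc1cc2ccc(=O)oc2c(OC)c1O | starting material
25 | 7-{[(1R,2R,6R)-1,6-dimethyl-3-(propan-2-ylidene)-2-(prop-2-en-1-yl)cyclohexyl]methoxy}-6,8-dimethoxy-2H-chromen-2-one | COc1cc2ccc(=O)oc2c(OC)c1OC[C@]1(C)[C@H](C)CCC(=C(C)C)[C@H]1CC=C | intermediate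
26 | B-alkyl-9-borabicyclo[3.3.1]nonane from 25 (boron on the terminal carbon) | COc1cc2ccc(=O)oc2c(OC)c1OC[C@]1(C)[C@H](C)CCC(=C(C)C)[C@H]1CCCB3C4CCCC3CCC4 | intermediate (not isolated)
27 | 7-{[(1R,2R,6R)-2-(3-hydroxypropyl)-1,6-dimethyl-3-(propan-2-ylidene)cyclohexyl]methoxy}-6,8-dimethoxy-2H-chromen-2-one | COc1cc2ccc(=O)oc2c(OC)c1OC[C@]1(C)[C@H](C)CCC(=C(C)C)[C@H]1CCCO | target

**Step count**
Total: 14 steps. Longest linear sequence: 13 steps (steps 1–7 and 9–14; step 8 is a one-step side branch).

**Steps most likely to fail**

Step 2. The cycloaddition to the β,β-disubstituted butenolide may be too slow, so that the diene decomposes or polymerises at 130 °C before the adduct accumulates, or the face selectivity erodes on long heating. Fallback, setting out from 3: the much more nucleophilic (E)-1-(dimethylamino)-3-(tert-butyldimethylsilyloxy)buta-1,3-diene is used in toluene at 60–80 °C. It should add with the same regiochemistry and the same anti-to-menthyloxy face selectivity to give the amino silyl enol ether cycloadduct F1. Dilute HCl in THF at 0 °C then hydrolyses the silyl enol ether and eliminates dimethylamine, and the route is rejoined at 6.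

Step 13. The SN2 displacement at the neopentyl CH2, flanked by two substituted ring carbons, may be so slow that the phosphonium intermediate is diverted (alkylation of the hydrazide, decay of the betaine) and the alcohol is returned. Fallback, setting out from 23: the alcohol is converted with Tf2O and 2,6-lutidine (CH2Cl2, −78 °C) into the neopentyl triflate F2. This is displaced by the pre-formed caesium phenoxide of 24 (Cs2CO3, DMF, 60 °C); the far better leaving group and the free phenoxide replace the redox condensation. The route is rejoined at 25.

Step 11. The Lewis-acid opening may be slow on the hindered oxolane, adventitious HBr may add to or shift the tetrasubstituted alkene, or the bromo alcohol may reclose on handling. Fallback, setting out from 20: reductive ether cleavage with LiAlH(Ot-Bu)3 and Et3B in tetrahydropyran at rt. The borane-activated ether is opened by hydride at the less hindered CH2, which gives the C2 methyl group and the C1 hydroxymethyl in one operation, with no halide intermediate and no Brønsted acid. No new compound is formed on this path (entry F0), and the route is rejoined at 23.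

**Further compounds**
F1 | step 2 | cis-fused (3S)-7-(dimethylamino)-3-menthyloxy-3a-methyl-5-(tert-butyldimethylsilyloxy)-3a,4,7,7a-tetrahydro-2-benzofuran-1(3H)-one, amino carbon as a mixture | C[C@H]1CC[C@@H]([C@H](C1)O[C@H]2OC(=O)[C@@H]3C(N(C)C)C=C(O[Si](C)(C)C(C)(C)C)C[C@]23C)C(C)C
F2 | step 13 | [(1R,2R,6R)-1,6-dimethyl-3-(propan-2-ylidene)-2-(prop-2-en-1-yl)cyclohexyl]methyl trifluoromethanesulfonate | FC(F)(F)S(=O)(=O)OC[C@]1(C)[C@H](C)CCC(=C(C)C)[C@H]1CC=C
F0 | step 11 | none | none
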